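Drimane locants are used for every intermediate, monocyclic ones included: ring A is C1–C5 and C10, ring B is C5–C10, C11 is the carbon on C9, C12 the methyl on C8.

## The problem

The target is a trans-fused decalin (drimane) with a quaternary C10 methyl, a C4 gem-dimethyl group, an equatorial C3 acetate, a C7=C8 alkene carrying the C8 methyl, and a C11 methylene on C9 that is etherified with umbelliferone. Its configuration is (3R,5S,9R,10R). Three of the four stereocentres (C5, C10, C9) are contiguous and C3 is remote. C10 is the hub: once C5 and C10 are trans, the axial C10 methyl decides the face on which reagents reach C9, and together with the axial C4 methyl it decides the face of hydride attack at C3. Absolute configuration therefore only has to be brought in at C5/C10, and a chiral-pool anchor can do that. The coumarin does not tolerate ozone, hydride or alkoxide, so it must be attached last. The acetate rules out strong nucleophiles once it is in place. C9 is allylic to the C7=C8 bond: a carbonyl at C11 would make C9 epimerisable and invite the alkene into the C8=C9 position, so C11 is best introduced at the alcohol oxidation level under kinetic control. The feature that opens the key step is the make-up of ring A: beyond C10 and C5 it holds only C4 (with the gem-dimethyl group), C3 (at an oxidation level an ester carbon can supply) and the two-carbon bridge C1–C2. If C9 is a carbonyl, C10 is its α-carbon and C5 its β-carbon. An enone C9–C10–C5 can then take the C3–C4 unit at C5 as an isobutyrate enolate equivalent, the resulting C10 enolate can take C1–C2 from an acrylate, and the acrylate-derived enolate at C2 can close on the C3 ester.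

## Retrosynthesis

**C11–O(aryl).** The bond between C11 and the phenolic oxygen is cut first, giving alcohol 16 and umbelliferone 17. A later cut would force the coumarin through ozonolysis, hydride reduction and enolate chemistry, none of which its lactone and 3,4-alkene tolerate. Alcohol 16 lacks the whole heterocycle and 17 is commercial. The forward step must substitute a β-branched primary carbon under neutral conditions that leave the acetate alone.

**C9–C11.** Alcohol 16 is traced to diene 14 (C9–H and C11–O added across the exocyclic alkene), and 14 to enone 13 by cutting the C9=C11 bond. Bringing C11 in as a formyl or ester group would put a carbonyl beside the labile C9 centre, whereas hydroboration sets C9 kinetically under control of the C10 methyl. Enone 13 has lost C11 and the C9 stereocentre and keeps only C3, C5 and C10. The forward steps need a methylenation that works on a hindered enone without touching the acetate, and a borane that picks the terminal alkene and the face anti to the C10 methyl.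

**C7 substituent and C3 acyl group.** The C7=C8 enone of 13 is read as the residue of a C7 substituent: 13 comes from β-acetoxy ketone 12, and 12 from hydroxy ketone 10, in which C7 carries an isopropenyl group. That group is the carvone stereocentre, which will have controlled C5; putting it back costs nothing in complexity and supplies the absolute configuration. Dehydrogenating a saturated C9 ketone instead would lack a handle, while elimination from 12 can go only one way because C10 has no hydrogen. The forward excision must spare the hindered C9 ketone, which favours a Criegee rearrangement over a peracid Baeyer–Villiger route.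

**C3 carbinol and C2 ester.** Alcohol 10 is the reduction product of diketone 9, and 9 is the decarboxylation product of β-keto ester 8. These functional-group changes add no stereocentre other than C3, which the ring system controls. The forward steps need a hydride that tells C3 from C9 and attacks axially, and a neutral dealkoxycarbonylation.

**Ring A: C1–C10 and C2–C3.** Both remaining ring A bonds are cut together, giving silyl enol ether 4 and methyl acrylate 5. Cutting C3–C4 or C4–C5 instead would leave the hindered bond next to the gem-dimethyl group for the ring closure. This cut lets the C9 carbonyl serve twice (as Michael acceptor before, as enolate precursor now) and delivers C3 as a ketone with the gem-dimethyl group already beside it. The bicycle becomes a monocycle plus a commodity three-carbon unit; one ring, two C–C bonds and the quaternary C10 stereocentre arise in one operation. The forward reaction needs a regiodefined C10 enolate, attack anti to the C5 side chain, and a Dieckmann closure in one direction only.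

**C4–C5 and C8–C12.** Enol ether 4 is cut at C4–C5 into enone 2 and silyl ketene acetal 3, the commercial silyl ketene acetal of methyl isobutyrate. Enone 2 is cut at its C8 methyl back to (S)-carvone 1. Both are single C–C bond formations on a chiral-pool enone; the conjugate addition must go anti to the isopropenyl group and must leave the silyl group on the C9 oxygen.

## Roads not taken

**Alternative 1:** Here C5–C10 and C8–C9 are cut together, so both rings come from an open chain. Trienal A2 carries an (E)-β-methyl enal (C9=C10, C11 as the aldehyde) tied through C1–C4 to a 2-silyloxy diene (C5=C6–C7=C8). An intramolecular Diels–Alder reaction would give decalin A1.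
- Merits: two rings and four stereocentres in one step. C11 arrives on C9 at a useful oxidation level, and the enal geometry guarantees its cis relation to the C10 methyl. In ring-forming efficiency and in the handling of C11 this road is better than the chosen one.
- Weak points: A2 is an acyclic trienal whose C3 stereocentre needs an asymmetric step, and whose two trisubstituted alkenes need geometric control, so it is reached only by a long linear sequence. The dienophile is β,β-disubstituted and must form the quaternary C10, which calls for Lewis acid activation that the silyl enol ether diene tolerates poorly. The trans ring fusion and the diene face rest only on the C3 silyloxy group. After the cyclisation the C7 oxygen has to be removed while the C7=C8 alkene is placed, next to an epimerisable C9 aldehyde, and the C3 protecting group has to be exchanged.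
- Against this the chosen plan sets a two-step access to the key-step precursor from the chiral pool and substrate control of every stereocentre from C5.

**Alternative 2:** Here only C3–C4 is cut, with (S)-carvone 1 serving as ring B and its stereocentre becoming C5. Keto aldehyde A4 (C10 quaternary, three-carbon aldehyde chain trans to the isopropenyl group) would be treated with a metal-hydride hydrogen-atom-transfer catalyst and a silane. The tertiary C4 radical formed from the isopropenyl group would add 6-exo to the C3 aldehyde to give hydroxy enone A3.
- Merits: A3 is the free alcohol of 13 and would be reached in about four steps instead of seven. The carvone stereocentre is kept instead of excised, the enone of ring B is there from the start, and the gem-dimethyl group comes from the isopropenyl carbons. In step economy this road is clearly better.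
- Weak points: addition of a carbon radical to an aldehyde is reversible and must be outrun by reduction of the alkoxy radical. Simple reduction of the isopropenyl group and of the aldehyde compete. The C3 configuration arises in the radical step with no element that secures the equatorial hydroxyl. A4 needs a second alkylation of a hindered enolate with a chain that carries a free or masked aldehyde.
- Against this the chosen plan sets a two-electron ring closure driven by β-keto ester enolate formation and a C3 centre set by a well-understood hydride reduction, at the price of three more steps.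

**Alternative 3:** Here C7–C8 and C9–C10 are cut, so ring B is made on a ring A diene. Diene A6 (C10=C5–C6=C7) and ynoate A7 would combine in an intermolecular Diels–Alder reaction to diene ester A5.
- Merits: it is the most convergent of the four plans, and C11 and the C8 methyl come with the dienophile.
- Weak points: the vinyl group of A6 is flanked by the gem-dimethyl group and the C10 methyl and is twisted out of the s-cis geometry. The fully substituted diene terminus must form the quaternary C10 with a weak dienophile. The C10 face is governed only by the remote C3 silyloxy group. A5 still lacks C5 and C9 as stereocentres, so a selective trans hydrogenation of C5=C6, a deconjugation of the C8=C9 ester with control at C9, an ester reduction and a protecting-group exchange would follow.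
- Three of four stereocentres would be set under weak control, so this road is inferior in selectivity although superior in convergence.

Key step: step 3

Remarks on the chemistry:
- C8 is a temporary stereocentre, drawn throughout as installed in step 1 (methyl trans to the isopropenyl group). In bicycles 8–12 this places it axial and syn to the C10 methyl, so epimerisation under the basic conditions of steps 3, 4 and 7 is expected. It is harmless, because both epimers give enone 13.
- β-Keto ester 8 is a keto–enol and C2-epimer mixture, and hydroperoxide 11 is a mixture at its ketal carbon; neither centre persists.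

## Route

Step 1
Reactants: 1 (S)-carvone
Product: 2 (5S,6R)-2,6-dimethyl-5-(prop-1-en-2-yl)cyclohex-2-en-1-one (trans-6-methylcarvone)
Conditions: LiN(iPr)2, THF, −78 °C; MeI, −78 → 0 °C
Reagents that add atoms: methyl iodide, CI
Why: Kinetic deprotonation of the cross-conjugated enone at the α′-carbon (C8) and SN2 methylation of the lithium dienolate (enolate alkylation); methyl iodide enters anti to the neighbouring isopropenyl group, so mainly the trans isomer is expected. The C8 centre is transient.

Step 2
Reactants: 2 trans-6-methylcarvone; 3 1-methoxy-2-methyl-1-(trimethylsilyloxy)prop-1-ene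
Product: 4 methyl 2-methyl-2-[2,4-dimethyl-5-(prop-1-en-2-yl)-3-(trimethylsilyloxy)cyclohex-2-en-1-yl]propanoate (side chain on C5 trans to the C7 isopropenyl group)
Conditions: 3 (1.3 equiv), Ph3CSbCl6 (5 mol%), CH2Cl2, −78 °C; pyridine quench, non-aqueous work-up
Reagents that add atoms: none
Why: Mukaiyama–Michael addition under trityl-cation catalysis: the ketene acetal attacks the activated enone at C5 and the silyl group ends on the C9 oxygen, so the C9–C10 enol ether forms regiospecifically. The nucleophile adds axially, anti to the pseudo-equatorial C7 isopropenyl group, which sets C5.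

Step 3
Reactants: 4 silyl enol ether; 5 methyl acrylate
Product: 8 methyl 7-isopropenyl-3,9-dioxo-11-nordrimane-2-carboxylate (trans-fused), via potassium enolate 6 (not isolated), via Michael adduct ester enolate 7 (not isolated)
Conditions: KOtBu (1.0 equiv), THF, −40 → 0 °C; then 5 (1.05 equiv, slow addition), −78 °C → rt; AcOH
Reagents that add atoms: none
Why: KOtBu attacks silicon and releases the tetrasubstituted C9–C10 potassium enolate 6 with the regiochemistry fixed in step 2 and with no proton source that could move it to C8; an alkoxide is chosen over an alkyllithium because the latter would also add to the C3 ester. Enolate 6 adds through C10 to methyl acrylate (Michael addition, C1–C10), and ester enolate 7 acylates through C2 on the C3 ester (Dieckmann condensation, C2–C3); the expelled methoxide deprotonates the β-keto ester, which pulls both equilibria forward. The closest known reaction type is the one-flask Michael–Dieckmann (Michael–Claisen) annulation of regiodefined ketone enolates with acrylates. Ring A closes in the 6-exo-trig mode, the attacked ester carbonyl lying outside the new ring. The one lasting new stereocentre, C10, is controlled by C5: in 6 the CMe2CO2Me group stands pseudoaxial to avoid allylic strain with the C10 methyl and covers one face, so the acrylate adds anti to it, C1 and C4 come out trans on ring B and the ring fusion is trans; C2 is enolised or epimeric and disappears in step 4. The step needs C- over O-alkylation and C10 over C8 selectivity, which the regiospecific enolate, the aprotic medium and the slow addition of a limiting amount of acrylate in the cold should secure. It also needs the right Claisen partner: only C2 carries an α-hydrogen between the two esters (C4 is quaternary), and closure from C8 would give bridged, non-enolisable diketones that revert by retro-Claisen cleavage, so the enolisable β-keto ester is the thermodynamic sink.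

Step 4
Reactants: 8 β-keto ester
Product: 9 7-isopropenyl-11-nordrimane-3,9-dione
Conditions: LiCl, H2O, DMSO, 150 °C
Reagents that add atoms: none
Why: Krapcho dealkoxycarbonylation: chloride demethylates the β-keto ester and the carboxylate loses CO2 through the C3 enolate, which water protonates. The ketones and the isopropenyl group are inert, and C2 becomes a methylene group.

Step 5
Reactants: 9 diketone
Product: 10 3-hydroxy-7-isopropenyl-11-nordriman-9-one (3-OH equatorial, cis to the C10 methyl)
Conditions: NaBH4, MeOH/CH2Cl2, −20 → 0 °C
Reagents that add atoms: none
Why: Chemoselective borohydride reduction: the C3 carbonyl has one unsubstituted α-carbon, whereas C9 lies between the quaternary C10 and the tertiary C8 under the axial C10 methyl. Hydride attacks C3 axially, on the face away from the axial C4 methyl, giving the equatorial alcohol as in 4,4-dimethyl-3-oxo terpenoids; this sets C3.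

Step 6
Reactants: 10 hydroxy ketone
Product: 12 3,7-diacetoxy-11-nordriman-9-one (7-OAc in the place of the isopropenyl group), via methoxy hydroperoxide 11 (not isolated)
Conditions: O3, CH2Cl2/MeOH, −78 °C; then Ac2O, Et3N, DMAP, 0 °C → rt
Reagents that add atoms: ozone, [O-][O+]=O; methanol, CO; acetic anhydride, CC(=O)OC(C)=O
Why: Ozonolysis of the only alkene in methanol gives formaldehyde and α-methoxy hydroperoxide 11; peracetylation triggers the Criegee rearrangement, in which C7 migrates from carbon to oxygen with retention and acetate demethylates the dialkoxycarbenium ion to the C7 acetate (its acetyl carbons are the former isopropenyl C–CH3, its carbonyl oxygen comes from methanol). The same reagent acetylates the C3 hydroxyl, and the hindered C9 ketone, which a peracid Baeyer–Villiger route would endanger, is untouched.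

Step 7
Reactants: 12 diacetate
Product: 13 3-acetoxy-11-nordrim-7-en-9-one
Conditions: DBU, CH2Cl2, rt
Reagents that add atoms: none
Why: E1cB β-elimination: DBU enolises the C9 ketone toward C8, the only α-position with a hydrogen, and acetate leaves from C7, so the C7=C8 alkene forms regiospecifically and in conjugation. Either C8 epimer converges here; the C3 acetate has no acidic β-relationship and stays.

Step 8
Reactants: 13 enone
Product: 14 3-acetoxydrima-7,9(11)-diene
Conditions: Zn, CH2Br2, TiCl4, THF, −40 → 5 °C; then 13, CH2Cl2, 0 °C → rt
Reagents that add atoms: dibromomethane, BrCBr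
Why: Lombardo methylenation: the gem-dimetallic methylene reagent from Zn, CH2Br2 and TiCl4 is non-basic, olefinates hindered and enolisable ketones in a 1,2 sense and leaves esters alone, so the C3 acetate should survive. No stereocentre is involved.

Step 9
Reactants: 14 diene
Product: 16 3-acetoxydrim-7-en-11-ol (C11 cis to the C10 methyl), via alkylborane 15 (not isolated)
Conditions: 9-BBN, THF, 0 °C → rt; then 30% H2O2, aq. NaOAc, 0 °C → rt
Reagents that add atoms: hydrogen peroxide, OO
Why: Hydroboration–oxidation: 9-BBN adds to the 1,1-disubstituted terminus of the diene (boron on C11, hydrogen on C9) far faster than to the trisubstituted C7=C8 bond. The axial C10 methyl screens one face of C9, so hydrogen is delivered anti to it and C11 ends equatorial, cis to the C10 methyl, which sets C9; buffered peroxide oxidation with retention at C11 spares the acetate.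

Step 10
Reactants: 16 alcohol; 17 umbelliferone
Product: 18 7-{[(1R,4aS,6R,8aR)-6-acetoxy-2,5,5,8a-tetramethyl-1,4,4a,5,6,7,8,8a-octahydronaphthalen-1-yl]methoxy}-2H-chromen-2-one (target; drimane descriptors 3R,5S,9R,10R)
Conditions: PPh3, DIAD, THF, 0 °C → rt
Reagents that add atoms: none
Why: Mitsunobu etherification: the acidic phenol protonates the betaine and its phenoxide displaces the oxyphosphonium group at primary C11 in an SN2 reaction. No stereocentre is involved, and acetate, lactone and alkene are inert to the neutral conditions.

## Compound list

1 | (S)-carvone | CC1=CC[C@@H](CC1=O)C(C)=C | starting material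
2 | (5S,6R)-2,6-dimethyl-5-(prop-1-en-2-yl)cyclohex-2-en-1-one (trans-6-methylcarvone) | O=C1C(C)=CC[C@H](C(C)=C)[C@H]1C | intermediate
3 | 1-methoxy-2-methyl-1-(trimethylsilyloxy)prop-1-ene | COC(O[Si](C)(C)C)=C(C)C | starting material
4 | methyl 2-methyl-2-[2,4-dimethyl-5-(prop-1-en-2-yl)-3-(trimethylsilyloxy)cyclohex-2-en-1-yl]propanoate (C5 side chain trans to C7 isopropenyl) | COC(=O)C(C)(C)[C@H]1C[C@H](C(C)=C)[C@@H](C)C(O[Si](C)(C)C)=C1C | intermediate
5 | methyl acrylate | C=CC(=O)OC | starting material
6 | potassium C9–C10 enolate corresponding to 4 | COC(=O)C(C)(C)[C@H]1C[C@H](C(C)=C)[C@@H](C)C([O-])=C1C.[K+] | intermediate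
7 | potassium ester enolate of the C10 Michael adduct (C1–C2 chain trans to the C5 side chain) | COC([O-])=CC[C@@]1(C)C(=O)[C@H](C)[C@@H](C(C)=C)C[C@@H]1C(C)(C)C(=O)OC.[K+] | intermediate
8 | methyl 7-isopropenyl-3,9-dioxo-11-nordrimane-2-carboxylate (trans-fused; C2 epimers and enol) | COC(=O)C1C[C@@]2(C)C(=O)[C@H](C)[C@@H](C(C)=C)C[C@@H]2C(C)(C)C1=O | intermediate
9 | 7-isopropenyl-11-nordrimane-3,9-dione | O=C1CC[C@@]2(C)C(=O)[C@H](C)[C@@H](C(C)=C)C[C@@H]2C1(C)C | intermediate
10 | 3-hydroxy-7-isopropenyl-11-nordriman-9-one (3-OH equatorial, cis to C10 methyl) | O[C@@H]1CC[C@@]2(C)C(=O)[C@H](C)[C@@H](C(C)=C)C[C@@H]2C1(C)C | intermediate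
11 | 3-hydroxy-7-(1-hydroperoxy-1-methoxyethyl)-11-nordriman-9-one | O[C@@H]1CC[C@@]2(C)C(=O)[C@H](C)[C@@H](C(C)(OC)OO)C[C@@H]2C1(C)C | intermediate
12 | 3,7-diacetoxy-11-nordriman-9-one | CC(=O)O[C@@H]1CC[C@@]2(C)C(=O)[C@H](C)[C@@H](OC(C)=O)C[C@@H]2C1(C)C | intermediate
13 | 3-acetoxy-11-nordrim-7-en-9-one | CC(=O)O[C@@H]1CC[C@@]2(C)C(=O)C(C)=CC[C@@H]2C1(C)C | intermediate
14 | 3-acetoxydrima-7,9(11)-diene | CC(=O)O[C@@H]1CC[C@@]2(C)C(=C)C(C)=CC[C@@H]2C1(C)C | intermediate
15 | 3-acetoxy-11-(9-borabicyclo[3.3.1]nonan-9-yl)drim-7-ene | CC(=O)O[C@@H]1CC[C@@]2(C)[C@H](CB3C4CCCC3CCC4)C(C)=CC[C@@H]2C1(C)C | intermediate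
16 | 3-acetoxydrim-7-en-11-ol (C11 cis to C10 methyl) | CC(=O)O[C@@H]1CC[C@@]2(C)[C@H](CO)C(C)=CC[C@@H]2C1(C)C | intermediate
17 | umbelliferone (7-hydroxycoumarin) | O=c1ccc2ccc(O)cc2o1 | starting material
18 | 7-{[(1R,4aS,6R,8aR)-6-acetoxy-2,5,5,8a-tetramethyl-1,4,4a,5,6,7,8,8a-octahydronaphthalen-1-yl]methoxy}-2H-chromen-2-one | CC(=O)O[C@@H]1CC[C@@]2(C)[C@H](COc3ccc4ccc(=O)oc4c3)C(C)=CC[C@@H]2C1(C)C | target

## Step count and least certain steps

Total: 10 steps. Longest linear sequence: 10 steps (1 → 18); compounds 3, 5 and 17 are bought.

**Step 3 (key step).**
- Risk: proton transfer from C8–H to ester enolate 7, which would lead to a second Michael addition at C8 or to acrylate oligomerisation. Slow closure onto the neopentyl-type C3 ester and incomplete facial selectivity at C10 are lesser risks.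
- Fallback, from 4 back to the route at 9: the second Michael addition is also run in the Mukaiyama mode, with no basic enolate. Addition of 4 to triethyl orthoacrylate under Ph3CSbCl6 catalysis in CH2Cl2 at −78 °C should give ketene diethyl acetal F1, which mild aqueous acid hydrolyses to keto diester F2. Dieckmann closure of F2 with KOtBu in THF should give ethyl β-keto ester F3, and LiCl in wet DMSO at 160 °C returns diketone 9.

**Step 8.**
- Risk: sluggish methylenation of the C9 carbonyl, which sits between a quaternary carbon and a substituted alkene carbon, with enolisation toward C6 or loss of the acetate as side processes.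
- Fallback, from 13 back at 14: a phosphorus ylide is used in excess and the acetate is sacrificed. Ph3PCH3Br and KOtBu in toluene at 90 °C should methylenate C9 and cleave the ester, giving hydroxy diene F8; Ac2O, pyridine and DMAP then restore 14.

**Step 9.**
- Risk: poor site selectivity on the conjugated diene (addition across C7=C8 or in a 1,4 sense) or insufficient facial bias at C9.
- Fallback, from 13 back at 16, bypassing 14 and 15: Corey–Chaykovsky epoxidation of 13 (Me3SI, KN(SiMe3)2, THF, −10 °C) should deliver the methylene anti to the C10 methyl and give vinyl epoxide F9, with its oxygen cis to that methyl. Palladium-catalysed formate hydrogenolysis of the vinyl epoxide (Pd2(dba)3·CHCl3, PBu3, HCO2H, Et3N, dioxane) transfers hydride to C9 with inversion and opens the epoxide to 16.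

**Step 5.**
- Risk: loss of chemoselectivity, hydride also attacking C9.
- Fallback, from 9 back at 13: the isopropenyl group is excised first. Ozonolysis of 9 in CH2Cl2/MeOH should give methoxy hydroperoxide F4, Criegee rearrangement (Ac2O, Et3N, DMAP) 7-acetoxy diketone F5, and DBU enedione F6. In F6 the C9 carbonyl is a cross-conjugated, doubly flanked enone carbonyl, so NaBH4 at −20 °C should reduce only C3 to hydroxy enone F7. Ac2O and pyridine then give 13.

**Step 10.**
- Risk: E2 loss of the activated C11 oxygen toward diene 14 and slow SN2 displacement at the β-branched carbon.
- Fallback, from 16 directly to 18 (no new compound, F0): the aryl–oxygen bond is formed instead of the C11–oxygen bond, by palladium-catalysed C–O coupling of 16 with 7-bromocoumarin ([Pd(allyl)Cl]2, RockPhos, Cs2CO3, toluene, 90 °C).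

## Further compounds

F1 | step 3 | methyl 2-[2-(3,3-diethoxyprop-2-en-1-yl)-2,4-dimethyl-3-oxo-5-(prop-1-en-2-yl)cyclohexyl]-2-methylpropanoate | CCOC(OCC)=CC[C@@]1(C)C(=O)[C@H](C)[C@@H](C(C)=C)C[C@@H]1C(C)(C)C(=O)OC
F2 | step 3 | methyl 2-[2-(3-ethoxy-3-oxopropyl)-2,4-dimethyl-3-oxo-5-(prop-1-en-2-yl)cyclohexyl]-2-methylpropanoate | CCOC(=O)CC[C@@]1(C)C(=O)[C@H](C)[C@@H](C(C)=C)C[C@@H]1C(C)(C)C(=O)OC
F3 | step 3 | ethyl 7-isopropenyl-3,9-dioxo-11-nordrimane-2-carboxylate | CCOC(=O)C1C[C@@]2(C)C(=O)[C@H](C)[C@@H](C(C)=C)C[C@@H]2C(C)(C)C1=O
F4 | step 5 | 7-(1-hydroperoxy-1-methoxyethyl)-11-nordrimane-3,9-dione | O=C1CC[C@@]2(C)C(=O)[C@H](C)[C@@H](C(C)(OC)OO)C[C@@H]2C1(C)C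
F5 | step 5 | 7-acetoxy-11-nordrimane-3,9-dione | O=C1CC[C@@]2(C)C(=O)[C@H](C)[C@@H](OC(C)=O)C[C@@H]2C1(C)C
F6 | step 5 | 11-nordrim-7-ene-3,9-dione | O=C1CC[C@@]2(C)C(=O)C(C)=CC[C@@H]2C1(C)C
F7 | step 5 | 3-hydroxy-11-nordrim-7-en-9-one | O[C@@H]1CC[C@@]2(C)C(=O)C(C)=CC[C@@H]2C1(C)C
F8 | step 8 | drima-7,9(11)-dien-3-ol | O[C@@H]1CC[C@@]2(C)C(=C)C(C)=CC[C@@H]2C1(C)C
F9 | step 9 | 3-acetoxy-9,11-epoxydrim-7-ene (epoxide oxygen cis to the C10 methyl) | CC(=O)O[C@@H]1CC[C@@]2(C)[C@@]3(CO3)C(C)=CC[C@@H]2C1(C)C
F0 | step 10 | none | none
A1 | alternative 1 | trans-fused 3,7-bis(tert-butyldimethylsilyloxy)drim-6-en-11-al | CC(C)(C)[Si](C)(C)O[C@@H]1CC[C@@]2(C)[C@H](C=O)[C@H](C)C(O[Si](C)(C)C(C)(C)C)=C[C@@H]2C1(C)C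
A2 | alternative 1 | (2E,8E,10Z)-6,10-bis(tert-butyldimethylsilyloxy)-3,7,7-trimethyldodeca-2,8,10-trienal | O=C/C=C(\C)CC[C@@H](O[Si](C)(C)C(C)(C)C)C(C)(C)/C=C/C(O[Si](C)(C)C(C)(C)C)=C/C
A3 | alternative 2 | 3-hydroxy-11-nordrim-7-en-9-one | O[C@@H]1CC[C@@]2(C)C(=O)C(C)=CC[C@@H]2C1(C)C
A4 | alternative 2 | 3-[1,3-dimethyl-2-oxo-6-(prop-1-en-2-yl)cyclohex-3-en-1-yl]propanal (chain trans to isopropenyl) | O=CCC[C@@]1(C)C(=O)C(C)=CC[C@@H]1C(C)=C
A5 | alternative 3 | methyl 3-(tert-butyldimethylsilyloxy)drima-5,8-dien-11-oate | CC(C)(C)[Si](C)(C)O[C@@H]1CC[C@@]2(C)C(C(=O)OC)=C(C)CC=C2C1(C)C
A6 | alternative 3 | tert-butyl[(2,2,4-trimethyl-3-vinylcyclohex-3-en-1-yl)oxy]dimethylsilane | C=CC1=C(C)CC[C@@H](O[Si](C)(C)C(C)(C)C)C1(C)C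
A7 | alternative 3 | methyl but-2-ynoate | CC#CC(=O)OC
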